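**Plan**
- Retrosynthesis: O1–C2 is cut first (intramolecular Mitsunobu etherification), then C4–C4a (C-acylation of the ring A dienolate), then the O5–CH3 bond, then C4a–C8a of ring A (Claisen reclosure of an opened enol lactone), and last the two C8–prenyl bonds.
- Enabling feature: ring A carries oxygen on C5, C7 and C8a around the quaternary C8, so it is a 2,2-diprenylcyclohexane-1,3,5-trione. That trione is a constitutional isomer of 6-methyl-3,3-diprenylpyran-2,4-dione, which comes from triacetic acid lactone by prenylation at its one nucleophilic carbon.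
- Forward order: the pyranone ring is diprenylated, then opened and reclosed to carbocyclic ring A; O5 is methylated, C4a is acylated with a three-carbon chain carrying the phenyl carbinol, and the dihydropyranone ring closes last.
- Stereochemistry: the only stereocentre, C2 (S), comes from commercial (R)-3-hydroxy-3-phenylpropanoic acid and is inverted in the closing Mitsunobu step.

Key step: step 3

Remark: atom labels follow the chromanone numbering of the target (O1, C2 to C4, C4a, C5 to C8, C8a); enolisable intermediates are written as one tautomer each.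

**Step 1**
Reactants: 1 3-methylbut-2-en-1-ol (prenol)
Product: 2 tert-butyl (3-methylbut-2-en-1-yl) carbonate
Conditions: Boc2O (1.2 equiv), Bu4NHSO4 (5 mol %), 30% aq. NaOH, CH2Cl2, 0 °C → rt
Reagents that add atoms: di-tert-butyl dicarbonate, CC(C)(C)OC(=O)OC(=O)OC(C)(C)C
Why: Phase-transfer O-acylation of a primary allylic alcohol with Boc2O is the standard preparation of allylic tert-butyl carbonates and should proceed without allylic transposition.

**Step 2**
Reactants: 3 4-hydroxy-6-methyl-2H-pyran-2-one (triacetic acid lactone); 2 tert-butyl (3-methylbut-2-en-1-yl) carbonate (2.1 equiv)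
Product: 5 6-methyl-3,3-bis(3-methylbut-2-en-1-yl)-2H-pyran-2,4(3H)-dione, via monoprenyl pyrone 4 (not isolated)
Conditions: Pd(PPh3)4 (5 mol %), THF, rt → 50 °C
Reagents that add atoms: none
Why: Tsuji–Trost allylic alkylation, in which zerovalent palladium ionises 2 with loss of CO2, the tert-butoxide set free deprotonates the acidic pyrone, and its soft C3 carbon attacks the unsubstituted terminus of the π-prenyl ligand twice; O-prenyl ethers formed on the way re-ionise under the catalyst and drain to the C3,C3-dialkylated dione, and tert-butoxide is too hindered to open the enol lactone of 5.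

**Step 3**
Reactants: 5 6-methyl-3,3-bis(3-methylbut-2-en-1-yl)-2H-pyran-2,4(3H)-dione
Product: 7 2,2-bis(3-methylbut-2-en-1-yl)cyclohexane-1,3,5-trione, via keto ester sodium salt 6 (not isolated)
Conditions: NaOMe (1.1 equiv), MeOH–THF, 0 °C → rt; evaporate; NaH (2.5 equiv), DME, 85 °C; then 1 M HCl, 0 °C
Reagents that add atoms: none
Why: Methoxide attacks the lactone carbonyl of 5, an enol ester whose tetrahedral intermediate expels a stabilised β-diketonate, and so cleaves the acyl–oxygen bond to give the sodium salt of keto ester 6. NaH then removes a proton from the terminal methyl group of this diketonate, and the dianion attacks the untouched, non-enolisable ester in a Claisen (Dieckmann-type) condensation that forms the C4a–C8a bond and expels methoxide, so that 5 is isomerised to carbocyclic ring A. The closest known reactions are the alkoxide-induced rearrangement of enol δ-lactones to cyclohexane-1,3-diones and the NaH-mediated acylation of β-diketones by esters at the terminal methyl group. The ring closes in the 6-exo-trig mode, helped by the gem-dialkyl effect of the two prenyl groups, and no stereocentre arises because C8 carries two identical substituents. The step needs methoxide to attack the lactone carbonyl in preference to conjugate addition at the methyl-bearing enone carbon, and C-acylation in preference to return to the lactone through oxygen: the first is favoured because the enol ester carbonyl is the hardest and most activated electrophile, the second because relactonisation is reversible (the methoxide set free reopens 5) whereas trione 7 leaves the equilibrium as its doubly deprotonated vinylogous carboxylate. The quaternary carbon installed in step 2 blocks enolisation next to the ester and aromatisation of the product, and since only about one equivalent of methoxide is present the non-enolisable 1,3-dione unit is not exposed to retro-Claisen cleavage.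

**Step 4**
Reactants: 7 2,2-bis(3-methylbut-2-en-1-yl)cyclohexane-1,3,5-trione
Product: 8 5-methoxy-2,2-bis(3-methylbut-2-en-1-yl)cyclohex-4-ene-1,3-dione
Conditions: MeOH, p-TsOH·H2O (5 mol %), 3 Å molecular sieves, rt
Reagents that add atoms: methanol, CO
Why: Acid-catalysed enol etherification of a cyclic 1,3-dione (vinylogous Fischer esterification), in which methanol adds to the protonated C5 carbonyl, the only one not flanked by the quaternary carbon, so that the O5 ether should form under both kinetic and thermodynamic control as with 4,4-dialkylcyclohexane-1,3-diones, while catalytic acid at room temperature should spare the prenyl groups.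

**Step 5**
Reactants: 9 (R)-3-hydroxy-3-phenylpropanoic acid
Product: 11 (R)-3-[(tert-butyldimethylsilyl)oxy]-3-phenylpropanoic acid, via silyl ester 10 (not isolated)
Conditions: TBSCl (2.4 equiv), imidazole (5 equiv), DMF, rt; then K2CO3 (1.5 equiv), THF–H2O, rt; 1 M HCl to pH 3, 0 °C
Reagents that add atoms: tert-butyldimethylsilyl chloride, CC(C)(C)[Si](C)(C)Cl
Why: Silylation of both the alcohol and the acid followed by selective hydrolysis of the much more labile silyl ester with aqueous carbonate is the standard route to a silyl-protected hydroxy acid, and the stereocentre is not involved and keeps its R configuration.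

**Step 6**
Reactants: 8 5-methoxy-2,2-bis(3-methylbut-2-en-1-yl)cyclohex-4-ene-1,3-dione; 11 (R)-3-[(tert-butyldimethylsilyl)oxy]-3-phenylpropanoic acid
Product: 13 5-hydroxy-3-methoxy-6,6-bis(3-methylbut-2-en-1-yl)-4-{(3R)-3-[(tert-butyldimethylsilyl)oxy]-3-phenylpropanoyl}cyclohexa-2,4-dien-1-one, via enol ester 12 (not isolated)
Conditions: DCC (1.2 equiv), 4-(dimethylamino)pyridine (1.2 equiv), CH2Cl2, 0 °C → rt
Reagents that add atoms: none
Why: Steglich esterification of the acidic dienol gives enol ester 12, which 4-(dimethylamino)pyridine converts by O-to-C acyl transfer through an acylpyridinium–dienolate ion pair, the known route from cyclic 1,3-diones to 2-acyl-1,3-diones; the two ring carbons flanking C5 are equivalent in the symmetric dienolate of 8, so only one C-acyl product can form, and its chelated acidic enol drives the shift.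

**Step 7**
Reactants: 13 5-hydroxy-3-methoxy-6,6-bis(3-methylbut-2-en-1-yl)-4-{(3R)-3-[(tert-butyldimethylsilyl)oxy]-3-phenylpropanoyl}cyclohexa-2,4-dien-1-one
Product: 14 5-hydroxy-4-[(3R)-3-hydroxy-3-phenylpropanoyl]-3-methoxy-6,6-bis(3-methylbut-2-en-1-yl)cyclohexa-2,4-dien-1-one
Conditions: HF·pyridine, pyridine, THF, 0 °C → rt
Reagents that add atoms: none
Why: Fluoride-mediated desilylation with buffered HF·pyridine cleaves the Si–O bond without base, so neither retro-aldol cleavage nor β-elimination of the benzylic β-hydroxy ketone is expected and the R centre stays untouched.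

**Step 8**
Reactants: 14 5-hydroxy-4-[(3R)-3-hydroxy-3-phenylpropanoyl]-3-methoxy-6,6-bis(3-methylbut-2-en-1-yl)cyclohexa-2,4-dien-1-one
Product: 15 griffinone A, (2S)-5-methoxy-8,8-bis(3-methylbut-2-en-1-yl)-2-phenyl-2,3-dihydro-4H-chromene-4,7(8H)-dione
Conditions: PPh3 (1.5 equiv), DIAD (1.5 equiv), THF, 0 °C; neutral work-up
Reagents that add atoms: none
Why: Intramolecular Mitsunobu etherification, in which the acidic enol O8a–H protonates the betaine, the benzylic alcohol is activated as its alkoxyphosphonium ion and the enolate oxygen displaces it in a 6-exo-tet SN2 closure with inversion, turning the R carbinol into the S-configured C2, as in the known Mitsunobu closure of 2'-hydroxy-β-hydroxydihydrochalcones to flavanones.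

**Compound list**
1 | 3-methylbut-2-en-1-ol (prenol) | CC(C)=CCO | starting material
2 | tert-butyl (3-methylbut-2-en-1-yl) carbonate | CC(C)=CCOC(=O)OC(C)(C)C | intermediate
3 | 4-hydroxy-6-methyl-2H-pyran-2-one (triacetic acid lactone) | CC1=CC(O)=CC(=O)O1 | starting material
4 | 4-hydroxy-6-methyl-3-(3-methylbut-2-en-1-yl)-2H-pyran-2-one | CC1=CC(O)=C(CC=C(C)C)C(=O)O1 | intermediate
5 | 6-methyl-3,3-bis(3-methylbut-2-en-1-yl)-2H-pyran-2,4(3H)-dione | CC1=CC(=O)C(CC=C(C)C)(CC=C(C)C)C(=O)O1 | intermediate
6 | methyl 2,2-bis(3-methylbut-2-en-1-yl)-3,5-dioxohexanoate (formed as its sodium diketonate) | COC(=O)C(CC=C(C)C)(CC=C(C)C)C(=O)CC(C)=O | intermediate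
7 | 2,2-bis(3-methylbut-2-en-1-yl)cyclohexane-1,3,5-trione | O=C1CC(=O)C(CC=C(C)C)(CC=C(C)C)C(=O)C1 | intermediate
8 | 5-methoxy-2,2-bis(3-methylbut-2-en-1-yl)cyclohex-4-ene-1,3-dione | COC1=CC(=O)C(CC=C(C)C)(CC=C(C)C)C(=O)C1 | intermediate
9 | (R)-3-hydroxy-3-phenylpropanoic acid | OC(=O)C[C@@H](O)c1ccccc1 | starting material
10 | tert-butyldimethylsilyl (R)-3-[(tert-butyldimethylsilyl)oxy]-3-phenylpropanoate | CC(C)(C)[Si](C)(C)OC(=O)C[C@@H](O[Si](C)(C)C(C)(C)C)c1ccccc1 | intermediate
11 | (R)-3-[(tert-butyldimethylsilyl)oxy]-3-phenylpropanoic acid | OC(=O)C[C@@H](O[Si](C)(C)C(C)(C)C)c1ccccc1 | intermediate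
12 | 3-methoxy-5-oxo-6,6-bis(3-methylbut-2-en-1-yl)cyclohexa-1,3-dien-1-yl (R)-3-[(tert-butyldimethylsilyl)oxy]-3-phenylpropanoate | COC1=CC(=O)C(CC=C(C)C)(CC=C(C)C)C(OC(=O)C[C@@H](O[Si](C)(C)C(C)(C)C)c2ccccc2)=C1 | intermediate
13 | 5-hydroxy-3-methoxy-6,6-bis(3-methylbut-2-en-1-yl)-4-{(3R)-3-[(tert-butyldimethylsilyl)oxy]-3-phenylpropanoyl}cyclohexa-2,4-dien-1-one | COC1=CC(=O)C(CC=C(C)C)(CC=C(C)C)C(O)=C1C(=O)C[C@@H](O[Si](C)(C)C(C)(C)C)c1ccccc1 | intermediate
14 | 5-hydroxy-4-[(3R)-3-hydroxy-3-phenylpropanoyl]-3-methoxy-6,6-bis(3-methylbut-2-en-1-yl)cyclohexa-2,4-dien-1-one | COC1=CC(=O)C(CC=C(C)C)(CC=C(C)C)C(O)=C1C(=O)C[C@@H](O)c1ccccc1 | intermediate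
15 | griffinone A, (2S)-5-methoxy-8,8-bis(3-methylbut-2-en-1-yl)-2-phenyl-2,3-dihydro-4H-chromene-4,7(8H)-dione | COC1=CC(=O)C(CC=C(C)C)(CC=C(C)C)C2=C1C(=O)C[C@@H](c1ccccc1)O2 | target

**Step count**
Total: 8 steps. Longest linear sequence: 7 steps (steps 1, 2, 3, 4, 6, 7, 8); step 5 is a one-step branch that joins at step 6.

**Steps most likely to fail**

Step 3 (ring opening and Claisen reclosure). Methoxide may add to the methyl-bearing enone carbon of 5 in a conjugate addition–elimination, opening the ring to a carboxylate that cannot reclose. The diketonate may also close so slowly that retro-Claisen cleavage next to the quaternary carbon takes over. The fallback builds ring A from acyclic pieces with a doubly activated nucleophilic carbon; it sets out from 2 and comes back at 7. Dimethyl malonate should be diprenylated with 2 under Pd(PPh3)4 in THF to dimethyl 2,2-bis(3-methylbut-2-en-1-yl)malonate F1. The dianion of methyl acetoacetate (NaH, then n-BuLi, THF, 0 °C) should be acylated at its terminal carbon by one ester group of F1 to give dimethyl 2,2-bis(3-methylbut-2-en-1-yl)-3,5-dioxoheptanedioate F2. NaOMe in MeOH should then close the ring by Dieckmann condensation of the C6 methylene onto the remaining ester, giving methyl 2,4,6-trioxo-3,3-bis(3-methylbut-2-en-1-yl)cyclohexane-1-carboxylate F3. Saponification and decarboxylation (aq. NaOH, then dilute HCl, 40 °C) should deliver 7.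

Step 8 (Mitsunobu closure). β-Elimination of the activated benzylic alcohol to a cinnamoyl dienone, or ionisation at the benzylic carbon, would erode or erase the stereochemical information. The product may also racemise by base-induced retro-oxa-Michael opening. The fallback gives up stereospecific closure for racemic closure and resolution; it sets out from 8 and comes back at 15. Cinnamic acid, DCC and 4-(dimethylamino)pyridine should give, by the same O-to-C acyl transfer as in step 6, 5-hydroxy-3-methoxy-6,6-bis(3-methylbut-2-en-1-yl)-4-[(E)-3-phenylprop-2-enoyl]cyclohexa-2,4-dien-1-one F4. NaOAc in ethanol at reflux should close it by oxa-Michael addition to racemic griffinone A F5. Preparative HPLC on a chiral stationary phase (cellulose tris(3,5-dimethylphenylcarbamate)) should then separate the enantiomers, the S enantiomer being 15.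

Step 2 (double prenylation of the pyrone). The ambident pyronate may react through oxygen, the nucleophile may attack the tertiary terminus of the π-prenyl ligand, the reaction may stall after one prenyl group, or a third prenylation may occur through the vinylogous enolate of 5. The fallback creates the quaternary carbon on a simple β-keto ester and dispenses with the pyranone; it sets out from 2 and comes back at 6. Double prenylation of methyl acetoacetate with 2 under Pd(PPh3)4 should give methyl 2,2-bis(3-methylbut-2-en-1-yl)-3-oxobutanoate F6. Its lithium enolate (LiN(i-Pr)2, THF, −78 °C; only the methyl group can enolise) should be acetylated with N-methoxy-N-methylacetamide to 6, here isolated as the free diketo ester. Compound 6 is then closed to 7 by the NaH stage of step 3.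

Further compounds
F1 | step 3 | dimethyl 2,2-bis(3-methylbut-2-en-1-yl)malonate | COC(=O)C(CC=C(C)C)(CC=C(C)C)C(=O)OC
F2 | step 3 | dimethyl 2,2-bis(3-methylbut-2-en-1-yl)-3,5-dioxoheptanedioate | COC(=O)CC(=O)CC(=O)C(CC=C(C)C)(CC=C(C)C)C(=O)OC
F3 | step 3 | methyl 2,4,6-trioxo-3,3-bis(3-methylbut-2-en-1-yl)cyclohexane-1-carboxylate | COC(=O)C1C(=O)CC(=O)C(CC=C(C)C)(CC=C(C)C)C1=O
F4 | step 8 | 5-hydroxy-3-methoxy-6,6-bis(3-methylbut-2-en-1-yl)-4-[(E)-3-phenylprop-2-enoyl]cyclohexa-2,4-dien-1-one | COC1=CC(=O)C(CC=C(C)C)(CC=C(C)C)C(O)=C1C(=O)/C=C/c1ccccc1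
F5 | step 8 | racemic griffinone A | COC1=CC(=O)C(CC=C(C)C)(CC=C(C)C)C2=C1C(=O)CC(c1ccccc1)O2
F6 | step 2 | methyl 2,2-bis(3-methylbut-2-en-1-yl)-3-oxobutanoate | COC(=O)C(CC=C(C)C)(CC=C(C)C)C(C)=O
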